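**Plan**

1. Retrosynthesis: the side-chain ester C–O bond is cut, the acrylic acid is traced back to an isopropenyl group (allylic C–H oxidation), and the cyclohexane ring is then cut twice: between the O-acyl carbinol carbon and the ring CH bearing the acrylate (carbonyl-ene retron), and between the quaternary methyl/vinyl carbon and the ring CH bearing the CH2=C(CH2OH) group (oxy-Cope retron).
2. Enabling feature of the six-membered ring: from the O-acyl carbinol carbon the ring CH2 is α and the quaternary carbon is β, and the next ring carbon carries a 1,1-disubstituted C=CH2 (a δ,ε-unsaturated aldehyde after a [3,3] shift). On its other side the carbinol carbon is flanked by a ring CH carrying a C(=CH2) unit trans to oxygen (an isopulegol-type homoallylic alcohol).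
3. Both cuts converge on one acyclic (Z)-dienyl carbinol. Its carbinol–CH2 bond is absent from the target; it is made on purpose by a propargylation as a temporary tether and is broken in the key step.
4. Forward: the chain is built linearly from (Z)-3-methylpent-2-en-4-yn-1-ol, an allenylboronate, 3-methylbut-2-enal and a hydroxymethylstannane. A one-flask anionic oxy-Cope/carbonyl-ene sequence then forms the only ring, and esterification, SeO2/MnO2/NaClO2 oxidation and PMB removal finish the synthesis.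
5. Stereochemistry: two catalyst-controlled carbinol centres (one is consumed in the key step, one stays as the ring CH–OH) and two defined alkene geometries are relayed through a chair [3,3] transition state into the quaternary centre and its neighbour. The ene chair then sets the last two ring centres all-trans.

Key step: step 11

Remark: the catalyst enantiomers named in steps 3 and 5 are those expected to give the 4R and 9S carbinols; if the facial sense is the opposite, the antipodal catalyst is used.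
Remark: the tert-butyl Still–Gennari phosphonate of step 13 is treated as a purchasable reagent.

**Route**

Step 1
Reactants: 1 (2Z)-3-methylpent-2-en-4-yn-1-ol
Product: 3 (2Z)-3-methyl-5-(trimethylsilyl)pent-2-en-4-yn-1-ol, via bis-silyl ether 2 (not isolated)
Conditions: n-BuLi (2.2 equiv), THF, −78 → 0 °C; Me3SiCl (2.3 equiv); then 1 M aq. HCl, 23 °C
Reagents that add atoms: chlorotrimethylsilane, C[Si](C)(C)Cl
Why: Double deprotonation and silylation at oxygen and at the alkyne carbon, then selective acid hydrolysis of the labile O–Si bond (standard capping of a terminal alkyne), should leave the Z alkene untouched.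

Step 2
Reactants: 3 (2Z)-3-methyl-5-(trimethylsilyl)pent-2-en-4-yn-1-ol
Product: 4 (2Z)-3-methyl-5-(trimethylsilyl)pent-2-en-4-ynal
Conditions: MnO2 (excess), CH2Cl2, 23 °C
Reagents that add atoms: none
Why: Allylic alcohol oxidation with MnO2 under neutral conditions should keep the Z enal geometry, and the linear alkyne cannot take part in an oxa-electrocyclisation.

Step 3
Reactants: 4 (2Z)-3-methyl-5-(trimethylsilyl)pent-2-en-4-ynal; 5 4,4,5,5-tetramethyl-2-(propa-1,2-dien-1-yl)-1,3,2-dioxaborolane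
Product: 6 (4R,5Z)-6-methyl-8-(trimethylsilyl)oct-5-ene-1,7-diyn-4-ol
Conditions: (R)-TRIP phosphoric acid (5 mol %), 4 Å MS, toluene, 0 °C; aqueous work-up
Reagents that add atoms: none
Why: Chiral phosphoric acid-catalysed propargylation with the allenylboronate (closed six-membered transition state, SE2′ transposition) should give the homopropargylic alcohol, the catalyst shielding one face of the conjugated aldehyde to set the 4R centre.

Step 4
Reactants: 6 (4R,5Z)-6-methyl-8-(trimethylsilyl)oct-5-ene-1,7-diyn-4-ol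
Product: 7 {[(4R,5Z)-6-methyl-8-(trimethylsilyl)oct-5-ene-1,7-diyn-4-yl]oxy}tri(propan-2-yl)silane
Conditions: iPr3SiOTf, 2,6-lutidine, CH2Cl2, −78 → 0 °C
Reagents that add atoms: triisopropylsilyl trifluoromethanesulfonate, CC(C)[Si](C(C)C)(C(C)C)OS(=O)(=O)C(F)(F)F
Why: Silylation of the only hydroxyl; the bulky silyl ether should not migrate under the NaH conditions of step 8 and leaves with fluoride together with the alkynylsilane in step 9.

Step 5
Reactants: 7 {[(4R,5Z)-6-methyl-8-(trimethylsilyl)oct-5-ene-1,7-diyn-4-yl]oxy}tri(propan-2-yl)silane; 8 3-methylbut-2-enal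
Product: 9 (3Z,5R,9S)-3,11-dimethyl-5-{[tri(propan-2-yl)silyl]oxy}-1-(trimethylsilyl)dodeca-3,10-diene-1,7-diyn-9-ol
Conditions: Me2Zn (3 equiv), (R,R)-ProPhenol (20 mol %), Ph3P=O (40 mol %), toluene, 4 °C
Reagents that add atoms: none
Why: Dinuclear zinc–ProPhenol catalysed enantioselective alkynylation of an α,β-unsaturated aldehyde should set the 9S carbinol under catalyst control, independent of the remote silyl ether centre.

Step 6
Reactants: 9 (3Z,5R,9S)-3,11-dimethyl-5-{[tri(propan-2-yl)silyl]oxy}-1-(trimethylsilyl)dodeca-3,10-diene-1,7-diyn-9-ol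
Product: 11 (3Z,5R,7Z,9S)-7-iodo-3,11-dimethyl-5-{[tri(propan-2-yl)silyl]oxy}-1-(trimethylsilyl)dodeca-3,7,10-trien-1-yn-9-ol, via cyclic alkenylalanate 10 (not isolated)
Conditions: NaAlH2(OCH2CH2OMe)2 (2.5 equiv), THF, 0 → 23 °C; then I2, THF, −78 °C
Reagents that add atoms: iodine, II
Why: Hydroxyl-directed trans-hydroalumination of the propargylic alcohol places aluminium on the distal alkyne carbon, cis to the carbinol carbon, in a five-membered alanate; iodinolysis with retention should give the Z iodoalkene (the capped enyne has no propargylic alkoxide and is not reduced).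

Step 7
Reactants: 11 (3Z,5R,7Z,9S)-7-iodo-3,11-dimethyl-5-{[tri(propan-2-yl)silyl]oxy}-1-(trimethylsilyl)dodeca-3,7,10-trien-1-yn-9-ol; 12 (tributylstannyl)methanol
Product: 13 (2Z,4S)-6-methyl-2-[(2R,3Z)-4-methyl-2-{[tri(propan-2-yl)silyl]oxy}-6-(trimethylsilyl)hex-3-en-5-yn-1-yl]hepta-2,5-diene-1,4-diol
Conditions: Pd(PPh3)4 (5 mol %), toluene, 90 °C
Reagents that add atoms: none
Why: Stille coupling with retention of alkene geometry transfers the hydroxymethyl group from tin, so CH2OH should end up cis to the carbinol carbon on the trisubstituted alkene.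

Step 8
Reactants: 13 (2Z,4S)-6-methyl-2-[(2R,3Z)-4-methyl-2-{[tri(propan-2-yl)silyl]oxy}-6-(trimethylsilyl)hex-3-en-5-yn-1-yl]hepta-2,5-diene-1,4-diol
Product: 14 {[(3Z,5R,7Z,9S)-9-[(4-methoxyphenyl)methoxy]-7-{[(4-methoxyphenyl)methoxy]methyl}-3,11-dimethyl-1-(trimethylsilyl)dodeca-3,7,10-trien-1-yn-5-yl]oxy}tri(propan-2-yl)silane
Conditions: NaH (3 equiv), 4-MeOC6H4CH2Cl (2.6 equiv), Bu4NI (cat.), THF/DMF, 0 → 23 °C
Reagents that add atoms: 4-methoxybenzyl chloride, COc1ccc(CCl)cc1
Why: Williamson etherification of both hydroxyls; PMB ethers are sterically small at oxygen, inert to amide base and removable oxidatively at the end.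

Step 9
Reactants: 14 {[(3Z,5R,7Z,9S)-9-[(4-methoxyphenyl)methoxy]-7-{[(4-methoxyphenyl)methoxy]methyl}-3,11-dimethyl-1-(trimethylsilyl)dodeca-3,7,10-trien-1-yn-5-yl]oxy}tri(propan-2-yl)silane
Product: 15 (3Z,5R,7Z,9S)-9-[(4-methoxyphenyl)methoxy]-7-{[(4-methoxyphenyl)methoxy]methyl}-3,11-dimethyldodeca-3,7,10-trien-1-yn-5-ol
Conditions: Bu4NF (3 equiv), THF, 0 → 23 °C
Reagents that add atoms: none
Why: Fluoride desilylation should cleave the O–Si bond of the silyl ether and the C(sp)–Si bond in the same pot, while PMB ethers are inert.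

Step 10
Reactants: 15 (3Z,5R,7Z,9S)-9-[(4-methoxyphenyl)methoxy]-7-{[(4-methoxyphenyl)methoxy]methyl}-3,11-dimethyldodeca-3,7,10-trien-1-yn-5-ol
Product: 16 (3Z,5R,7Z,9S)-9-[(4-methoxyphenyl)methoxy]-7-{[(4-methoxyphenyl)methoxy]methyl}-3,11-dimethyldodeca-1,3,7,10-tetraen-5-ol
Conditions: H2 (1 atm), Pd/CaCO3/Pb(OAc)2 (Lindlar), quinoline, EtOAc, 23 °C
Reagents that add atoms: none
Why: Lindlar semihydrogenation should stop at the alkene for the terminal alkyne of the conjugated enyne, leaving trisubstituted alkenes, benzylic ethers and the existing Z geometry untouched.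

Step 11
Reactants: 16 (3Z,5R,7Z,9S)-9-[(4-methoxyphenyl)methoxy]-7-{[(4-methoxyphenyl)methoxy]methyl}-3,11-dimethyldodeca-1,3,7,10-tetraen-5-ol
Product: 19 (1S,2R,3R,4S,5R)-5-ethenyl-3-[(4-methoxyphenyl)methoxy]-4-{3-[(4-methoxyphenyl)methoxy]prop-1-en-2-yl}-5-methyl-2-(prop-1-en-2-yl)cyclohexan-1-ol, via potassium enolate 17 (not isolated), via aldehyde 18 (not isolated)
Conditions: KN(SiMe3)2 (1.3 equiv), 18-crown-6 (1.5 equiv), toluene, 0 → 40 °C; AcOH (1.3 equiv), −78 °C; Me2AlCl (5 equiv), CH2Cl2, −78 → −30 °C (one flask)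
Reagents that add atoms: none
Why: The potassium alkoxide of 16 should undergo an anionic oxy-Cope [3,3] shift through a chair with the alkoxide oxygen equatorial (axial, it would be 1,3-diaxial to the cis vinyl group): the carbinol–CH2 tether breaks and the methyl/vinyl-bearing alkene carbon bonds to the alkene carbon next to the PMB-oxy centre, so the 5R carbinol and the 3Z and 7Z geometries fix the quaternary centre (R) and its neighbour (S), with allylic 1,3-strain at the 9S centre (hydrogen in the alkene plane, alkenyl group anti to the forming bond) making this the matched case. Protonation of enolate 17 gives aldehyde 18, whose Me2AlCl complex closes the only ring by a type 1 intramolecular carbonyl-ene reaction (six-membered ring, exo with respect to both C=O and C=C, chair transition state), the hydrogen of the E methyl group passing to oxygen. The closest known reaction types are the tandem oxy-Cope/ene sequence and the Lewis acid cyclisation of citronellal to isopulegol. In the ene chair the PMB-oxy group is equatorial because allylic strain with the Z methyl group keeps its C–H bond in the alkene plane, and the carbonyl oxygen is equatorial because an axial oxygen would be 1,3-diaxial to the axial vinyl group; this gives the all-trans O, C, O array (1S,2R). The step needs site selectivity for the prenyl-type alkene over the 2-(PMB-oxymethyl)allyl alkene (a type 2 closure), which should hold because that path puts positive charge β to an aluminium-bound ether oxygen, and it needs the [3,3] shift to outrun a 1,5-hydrogen shift of the Z-dienyl alkoxide, which is expected at or below 40 °C.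

Step 12
Reactants: 20 (2Z)-but-2-ene-1,4-diyl diacetate
Product: 22 2-oxoethyl acetate, via ozonide 21 (not isolated)
Conditions: O3, CH2Cl2, −78 °C; Me2S, −78 → 23 °C
Reagents that add atoms: ozone, [O-][O+]=O
Why: Ozonolysis of the symmetrical alkene with reductive work-up should give two equivalents of the aldehyde, used crude.

Step 13
Reactants: 22 2-oxoethyl acetate; 23 tert-butyl 2-[bis(2,2,2-trifluoroethoxy)phosphoryl]propanoate
Product: 24 tert-butyl (2Z)-4-(acetyloxy)-2-methylbut-2-enoate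
Conditions: KN(SiMe3)2, 18-crown-6, THF, −78 °C
Reagents that add atoms: none
Why: Still–Gennari olefination with the bis(trifluoroethyl) phosphonate and a dissociated potassium base should give the Z trisubstituted enoate under kinetic control.

Step 14
Reactants: 24 tert-butyl (2Z)-4-(acetyloxy)-2-methylbut-2-enoate
Product: 25 (2Z)-4-(acetyloxy)-2-methylbut-2-enoic acid
Conditions: CF3CO2H, CH2Cl2, 0 → 23 °C
Reagents that add atoms: none
Why: Acidolysis of the tert-butyl ester (loss of isobutene) frees the acid without touching the acetate, and because the γ-oxygen is already acylated the Z acid cannot lactonise.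

Step 15
Reactants: 19 (1S,2R,3R,4S,5R)-5-ethenyl-3-[(4-methoxyphenyl)methoxy]-4-{3-[(4-methoxyphenyl)methoxy]prop-1-en-2-yl}-5-methyl-2-(prop-1-en-2-yl)cyclohexan-1-ol; 25 (2Z)-4-(acetyloxy)-2-methylbut-2-enoic acid
Product: 27 (1S,2R,3R,4S,5R)-5-ethenyl-3-[(4-methoxyphenyl)methoxy]-4-{3-[(4-methoxyphenyl)methoxy]prop-1-en-2-yl}-5-methyl-2-(prop-1-en-2-yl)cyclohexyl (2Z)-4-(acetyloxy)-2-methylbut-2-enoate, via mixed anhydride 26 (not isolated)
Conditions: 2,4,6-Cl3C6H2COCl, Et3N, toluene, 23 °C; then 19, DMAP, toluene, 23 °C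
Reagents that add atoms: none
Why: Yamaguchi esterification through the mixed anhydride should acylate the single free, equatorial secondary hydroxyl; the method is chosen because it preserves angelate-type Z geometry.

Step 16
Reactants: 27 (1S,2R,3R,4S,5R)-5-ethenyl-3-[(4-methoxyphenyl)methoxy]-4-{3-[(4-methoxyphenyl)methoxy]prop-1-en-2-yl}-5-methyl-2-(prop-1-en-2-yl)cyclohexyl (2Z)-4-(acetyloxy)-2-methylbut-2-enoate
Product: 28 (1S,2R,3R,4S,5R)-5-ethenyl-2-(3-hydroxyprop-1-en-2-yl)-3-[(4-methoxyphenyl)methoxy]-4-{3-[(4-methoxyphenyl)methoxy]prop-1-en-2-yl}-5-methylcyclohexyl (2Z)-4-(acetyloxy)-2-methylbut-2-enoate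
Conditions: SeO2 (0.3 equiv), t-BuOOH (3 equiv), CH2Cl2, 23 °C
Reagents that add atoms: selenium dioxide (oxygen carrier), O=[Se]=O; tert-butyl hydroperoxide (terminal oxidant), CC(C)(C)OO
Why: SeO2 allylic oxidation (ene reaction, then [2,3] shift) should hydroxylate the methyl group of the isopropenyl unit; the other 1,1-disubstituted alkene is deactivated by its allylic ether oxygen, the vinyl group has no allylic hydrogen and the enoate is electron-poor.

Step 17
Reactants: 28 (1S,2R,3R,4S,5R)-5-ethenyl-2-(3-hydroxyprop-1-en-2-yl)-3-[(4-methoxyphenyl)methoxy]-4-{3-[(4-methoxyphenyl)methoxy]prop-1-en-2-yl}-5-methylcyclohexyl (2Z)-4-(acetyloxy)-2-methylbut-2-enoate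
Product: 29 (1S,2R,3R,4S,5R)-5-ethenyl-3-[(4-methoxyphenyl)methoxy]-4-{3-[(4-methoxyphenyl)methoxy]prop-1-en-2-yl}-5-methyl-2-(3-oxoprop-1-en-2-yl)cyclohexyl (2Z)-4-(acetyloxy)-2-methylbut-2-enoate
Conditions: MnO2 (excess), CH2Cl2, 23 °C
Reagents that add atoms: none
Why: MnO2 oxidation of the primary allylic alcohol should give the α-methylene aldehyde and converges any aldehyde already formed in step 16.

Step 18
Reactants: 29 (1S,2R,3R,4S,5R)-5-ethenyl-3-[(4-methoxyphenyl)methoxy]-4-{3-[(4-methoxyphenyl)methoxy]prop-1-en-2-yl}-5-methyl-2-(3-oxoprop-1-en-2-yl)cyclohexyl (2Z)-4-(acetyloxy)-2-methylbut-2-enoate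
Product: 30 2-[(1R,2R,3S,4R,6S)-6-{[(2Z)-4-(acetyloxy)-2-methylbut-2-enoyl]oxy}-4-ethenyl-2-[(4-methoxyphenyl)methoxy]-3-{3-[(4-methoxyphenyl)methoxy]prop-1-en-2-yl}-4-methylcyclohexyl]prop-2-enoic acid
Conditions: NaClO2, NaH2PO4, 2-methylbut-2-ene, t-BuOH/H2O, 0 → 23 °C
Reagents that add atoms: sodium chlorite, [Na+].[O-]Cl=O
Why: Pinnick oxidation should convert the enal into the acrylic acid without touching alkenes (hypochlorous acid is scavenged), esters or PMB ethers.

Step 19
Reactants: 30 2-[(1R,2R,3S,4R,6S)-6-{[(2Z)-4-(acetyloxy)-2-methylbut-2-enoyl]oxy}-4-ethenyl-2-[(4-methoxyphenyl)methoxy]-3-{3-[(4-methoxyphenyl)methoxy]prop-1-en-2-yl}-4-methylcyclohexyl]prop-2-enoic acid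
Product: 31 2-[(1S,2R,3S,4R,6S)-6-{[(2Z)-4-(acetyloxy)-2-methylbut-2-enoyl]oxy}-4-ethenyl-2-hydroxy-3-(3-hydroxyprop-1-en-2-yl)-4-methylcyclohexyl]prop-2-enoic acid (CNP0261293.4)
Conditions: DDQ (3 equiv), CH2Cl2/pH 7 phosphate buffer, 0 → 23 °C
Reagents that add atoms: none
Why: Oxidative cleavage of both PMB ethers with DDQ under buffered, near-neutral conditions should free the secondary and the primary allylic hydroxyl without acid or base, so the acetate, the Z enoate and the γ-hydroxy acid (no lactonisation) survive.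

**Compound list**

1 | (2Z)-3-methylpent-2-en-4-yn-1-ol | C#C/C(C)=C\CO | starting material
2 | trimethyl{[(2Z)-3-methyl-5-(trimethylsilyl)pent-2-en-4-yn-1-yl]oxy}silane | C[Si](C)(C)C#C/C(C)=C\CO[Si](C)(C)C | intermediate
3 | (2Z)-3-methyl-5-(trimethylsilyl)pent-2-en-4-yn-1-ol | C[Si](C)(C)C#C/C(C)=C\CO | intermediate
4 | (2Z)-3-methyl-5-(trimethylsilyl)pent-2-en-4-ynal | C[Si](C)(C)C#C/C(C)=C\C=O | intermediate
5 | 4,4,5,5-tetramethyl-2-(propa-1,2-dien-1-yl)-1,3,2-dioxaborolane | C=C=CB1OC(C)(C)C(C)(C)O1 | starting material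
6 | (4R,5Z)-6-methyl-8-(trimethylsilyl)oct-5-ene-1,7-diyn-4-ol | C[Si](C)(C)C#C/C(C)=C\[C@H](O)CC#C | intermediate
7 | {[(4R,5Z)-6-methyl-8-(trimethylsilyl)oct-5-ene-1,7-diyn-4-yl]oxy}tri(propan-2-yl)silane | C[Si](C)(C)C#C/C(C)=C\[C@H](O[Si](C(C)C)(C(C)C)C(C)C)CC#C | intermediate
8 | 3-methylbut-2-enal | CC(C)=CC=O | starting material
9 | (3Z,5R,9S)-3,11-dimethyl-5-{[tri(propan-2-yl)silyl]oxy}-1-(trimethylsilyl)dodeca-3,10-diene-1,7-diyn-9-ol | C[Si](C)(C)C#C/C(C)=C\[C@H](O[Si](C(C)C)(C(C)C)C(C)C)CC#C[C@@H](O)C=C(C)C | intermediate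
10 | sodium alkenylalanate from trans-hydroalumination of 9 (2,5-dihydro-1,2-oxaluminol-2-uide ring: Al on C7 of the chain and bound to the C9 oxygen, two 2-methoxyethoxy groups on Al) | [Na+].COCCO[Al-]1(OCCOC)O[C@@H](C=C(C)C)C=C1C[C@@H](O[Si](C(C)C)(C(C)C)C(C)C)/C=C(C)\C#C[Si](C)(C)C | intermediate
11 | (3Z,5R,7Z,9S)-7-iodo-3,11-dimethyl-5-{[tri(propan-2-yl)silyl]oxy}-1-(trimethylsilyl)dodeca-3,7,10-trien-1-yn-9-ol | C[Si](C)(C)C#C/C(C)=C\[C@H](O[Si](C(C)C)(C(C)C)C(C)C)C/C(I)=C/[C@@H](O)C=C(C)C | intermediate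
12 | (tributylstannyl)methanol | OC[Sn](CCCC)(CCCC)CCCC | starting material
13 | (2Z,4S)-6-methyl-2-[(2R,3Z)-4-methyl-2-{[tri(propan-2-yl)silyl]oxy}-6-(trimethylsilyl)hex-3-en-5-yn-1-yl]hepta-2,5-diene-1,4-diol | C[Si](C)(C)C#C/C(C)=C\[C@H](O[Si](C(C)C)(C(C)C)C(C)C)C/C(CO)=C/[C@@H](O)C=C(C)C | intermediate
14 | {[(3Z,5R,7Z,9S)-9-[(4-methoxyphenyl)methoxy]-7-{[(4-methoxyphenyl)methoxy]methyl}-3,11-dimethyl-1-(trimethylsilyl)dodeca-3,7,10-trien-1-yn-5-yl]oxy}tri(propan-2-yl)silane | C[Si](C)(C)C#C/C(C)=C\[C@H](O[Si](C(C)C)(C(C)C)C(C)C)C/C(COCc1ccc(OC)cc1)=C/[C@@H](OCc1ccc(OC)cc1)C=C(C)C | intermediate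
15 | (3Z,5R,7Z,9S)-9-[(4-methoxyphenyl)methoxy]-7-{[(4-methoxyphenyl)methoxy]methyl}-3,11-dimethyldodeca-3,7,10-trien-1-yn-5-ol | C#C/C(C)=C\[C@H](O)C/C(COCc1ccc(OC)cc1)=C/[C@@H](OCc1ccc(OC)cc1)C=C(C)C | intermediate
16 | (3Z,5R,7Z,9S)-9-[(4-methoxyphenyl)methoxy]-7-{[(4-methoxyphenyl)methoxy]methyl}-3,11-dimethyldodeca-1,3,7,10-tetraen-5-ol | C=C/C(C)=C\[C@H](O)C/C(COCc1ccc(OC)cc1)=C/[C@@H](OCc1ccc(OC)cc1)C=C(C)C | intermediate
17 | potassium (1E,3S,4S,5S)-3-ethenyl-5-[(4-methoxyphenyl)methoxy]-4-{3-[(4-methoxyphenyl)methoxy]prop-1-en-2-yl}-3,7-dimethylocta-1,6-dien-1-olate | [K+].[O-]/C=C/[C@](C)(C=C)[C@@H](C(=C)COCc1ccc(OC)cc1)[C@@H](OCc1ccc(OC)cc1)C=C(C)C | intermediate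
18 | (3R,4S,5S)-3-ethenyl-5-[(4-methoxyphenyl)methoxy]-4-{3-[(4-methoxyphenyl)methoxy]prop-1-en-2-yl}-3,7-dimethyloct-6-enal | O=CC[C@](C)(C=C)[C@@H](C(=C)COCc1ccc(OC)cc1)[C@@H](OCc1ccc(OC)cc1)C=C(C)C | intermediate
19 | (1S,2R,3R,4S,5R)-5-ethenyl-3-[(4-methoxyphenyl)methoxy]-4-{3-[(4-methoxyphenyl)methoxy]prop-1-en-2-yl}-5-methyl-2-(prop-1-en-2-yl)cyclohexan-1-ol | C=C[C@@]1(C)C[C@H](O)[C@@H](C(C)=C)[C@H](OCc2ccc(OC)cc2)[C@@H]1C(=C)COCc1ccc(OC)cc1 | intermediate
20 | (2Z)-but-2-ene-1,4-diyl diacetate | CC(=O)OC/C=C\COC(C)=O | starting material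
21 | 1,2,4-trioxolane-3,5-diylbis(methylene) diacetate | CC(=O)OCC1OOC(COC(C)=O)O1 | intermediate
22 | 2-oxoethyl acetate | CC(=O)OCC=O | intermediate
23 | tert-butyl 2-[bis(2,2,2-trifluoroethoxy)phosphoryl]propanoate | CC(C(=O)OC(C)(C)C)P(=O)(OCC(F)(F)F)OCC(F)(F)F | starting material
24 | tert-butyl (2Z)-4-(acetyloxy)-2-methylbut-2-enoate | CC(C)(C)OC(=O)/C(C)=C\COC(C)=O | intermediate
25 | (2Z)-4-(acetyloxy)-2-methylbut-2-enoic acid | OC(=O)/C(C)=C\COC(C)=O | intermediate
26 | (2Z)-4-(acetyloxy)-2-methylbut-2-enoic 2,4,6-trichlorobenzoic anhydride | O=C(OC(=O)/C(C)=C\COC(C)=O)c1c(Cl)cc(Cl)cc1Cl | intermediate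
27 | (1S,2R,3R,4S,5R)-5-ethenyl-3-[(4-methoxyphenyl)methoxy]-4-{3-[(4-methoxyphenyl)methoxy]prop-1-en-2-yl}-5-methyl-2-(prop-1-en-2-yl)cyclohexyl (2Z)-4-(acetyloxy)-2-methylbut-2-enoate | C=C[C@@]1(C)C[C@H](OC(=O)/C(C)=C\COC(C)=O)[C@@H](C(C)=C)[C@H](OCc2ccc(OC)cc2)[C@@H]1C(=C)COCc1ccc(OC)cc1 | intermediate
28 | (1S,2R,3R,4S,5R)-5-ethenyl-2-(3-hydroxyprop-1-en-2-yl)-3-[(4-methoxyphenyl)methoxy]-4-{3-[(4-methoxyphenyl)methoxy]prop-1-en-2-yl}-5-methylcyclohexyl (2Z)-4-(acetyloxy)-2-methylbut-2-enoate | C=C[C@@]1(C)C[C@H](OC(=O)/C(C)=C\COC(C)=O)[C@@H](C(=C)CO)[C@H](OCc2ccc(OC)cc2)[C@@H]1C(=C)COCc1ccc(OC)cc1 | intermediate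
29 | (1S,2R,3R,4S,5R)-5-ethenyl-3-[(4-methoxyphenyl)methoxy]-4-{3-[(4-methoxyphenyl)methoxy]prop-1-en-2-yl}-5-methyl-2-(3-oxoprop-1-en-2-yl)cyclohexyl (2Z)-4-(acetyloxy)-2-methylbut-2-enoate | C=C[C@@]1(C)C[C@H](OC(=O)/C(C)=C\COC(C)=O)[C@@H](C(=C)C=O)[C@H](OCc2ccc(OC)cc2)[C@@H]1C(=C)COCc1ccc(OC)cc1 | intermediate
30 | 2-[(1R,2R,3S,4R,6S)-6-{[(2Z)-4-(acetyloxy)-2-methylbut-2-enoyl]oxy}-4-ethenyl-2-[(4-methoxyphenyl)methoxy]-3-{3-[(4-methoxyphenyl)methoxy]prop-1-en-2-yl}-4-methylcyclohexyl]prop-2-enoic acid | C=C[C@@]1(C)C[C@H](OC(=O)/C(C)=C\COC(C)=O)[C@@H](C(=C)C(=O)O)[C@H](OCc2ccc(OC)cc2)[C@@H]1C(=C)COCc1ccc(OC)cc1 | intermediate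
31 | 2-[(1S,2R,3S,4R,6S)-6-{[(2Z)-4-(acetyloxy)-2-methylbut-2-enoyl]oxy}-4-ethenyl-2-hydroxy-3-(3-hydroxyprop-1-en-2-yl)-4-methylcyclohexyl]prop-2-enoic acid | C=C[C@@]1(C)C[C@H](OC(=O)/C(C)=C\COC(C)=O)[C@@H](C(=C)C(=O)O)[C@H](O)[C@@H]1C(=C)CO | target

**Count and risks**

Total step count: 19. Longest linear sequence: 16 steps (steps 1–11 and 15–19); steps 12–14 are a three-step side branch.

Steps most likely to fail:

Step 11. The alkoxide-accelerated [3,3] shift may lose to anion-driven side paths: a 1,5-hydrogen shift of the Z-dienyl alkoxide to a dienolate, or β-loss of PMB-oxide from the carbon that gains negative charge. The chair may also leak to the axial-oxygen alternative. The fallback is neutral and runs at the alkyne stage, where a 1,5-hydrogen shift is impossible. It sets out from 15: Me3SiCl and imidazole give the O-trimethylsilyl ether F1; a thermal siloxy-Cope rearrangement (o-dichlorobenzene, 200 °C) gives the silyl enol ether F2; citric acid in aqueous methanol gives the ethynyl aldehyde F3; Me2AlCl in CH2Cl2 at −78 °C closes it by the same carbonyl-ene reaction to the ethynyl cyclohexanol F4; Lindlar semihydrogenation as in step 10 then comes back to the route at 19.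

Step 16. The selenium ene oxidation may fail to discriminate between the two 1,1-disubstituted alkenes, or may oxidise the allylic PMB ether away. The fallback uses the free hydroxyl as a directing group and sets out from 19: VO(acac)2 with t-BuOOH epoxidises only the homoallylic isopropenyl alkene to the epoxy alcohol F5 (either epoxide epimer serves); Yamaguchi esterification with 25 as in step 15 gives the epoxy ester F6; titanocene-mediated radical opening of the 2,2-disubstituted epoxide with β-hydride elimination (Cp2TiCl2, Mn dust, 2,4,6-collidine hydrochloride, THF) isomerises it to the 2-substituted allylic alcohol and comes back to the route at 28.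

Step 5. Facial selectivity may be poor, or addition of the alkynylzinc to the hindered β,β-disubstituted enal may be slow. The fallback separates C–C bond formation from the creation of the stereocentre and sets out from 7: lithiation (n-BuLi, THF, −78 °C) and acylation with N-methoxy-N,3-dimethylbut-2-enamide give the ynone F7; Noyori asymmetric transfer hydrogenation of the alkynyl ketone (RuCl[(S,S)-TsDPEN](p-cymene), i-PrOH) then comes back to the route at 9.

**Further compounds**

F1 | step 11 | O-trimethylsilyl ether of 15 | C#C/C(C)=C\[C@H](O[Si](C)(C)C)C/C(COCc1ccc(OC)cc1)=C/[C@@H](OCc1ccc(OC)cc1)C=C(C)C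
F2 | step 11 | (E)-trimethylsilyl enol ether of aldehyde F3 | C[Si](C)(C)O/C=C/[C@](C)(C#C)[C@@H](C(=C)COCc1ccc(OC)cc1)[C@@H](OCc1ccc(OC)cc1)C=C(C)C
F3 | step 11 | ethynyl analogue of aldehyde 18 (ethynyl in place of ethenyl on the quaternary carbon) | O=CC[C@](C)(C#C)[C@@H](C(=C)COCc1ccc(OC)cc1)[C@@H](OCc1ccc(OC)cc1)C=C(C)C
F4 | step 11 | ethynyl analogue of cyclohexanol 19 (ethynyl in place of ethenyl) | C#C[C@@]1(C)C[C@H](O)[C@@H](C(C)=C)[C@H](OCc2ccc(OC)cc2)[C@@H]1C(=C)COCc1ccc(OC)cc1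
F5 | step 16 | epoxide of 19 at the isopropenyl group (2-methyloxiran-2-yl in place of prop-1-en-2-yl, either epimer at the epoxide carbon) | C=C[C@@]1(C)C[C@H](O)[C@@H](C2(C)CO2)[C@H](OCc2ccc(OC)cc2)[C@@H]1C(=C)COCc1ccc(OC)cc1
F6 | step 16 | (2Z)-4-(acetyloxy)-2-methylbut-2-enoate ester of F5 | C=C[C@@]1(C)C[C@H](OC(=O)/C(C)=C\COC(C)=O)[C@@H](C2(C)CO2)[C@H](OCc2ccc(OC)cc2)[C@@H]1C(=C)COCc1ccc(OC)cc1
F7 | step 5 | (3Z,5R)-3,11-dimethyl-5-{[tri(propan-2-yl)silyl]oxy}-1-(trimethylsilyl)dodeca-3,10-diene-1,7-diyn-9-one | C[Si](C)(C)C#C/C(C)=C\[C@H](O[Si](C(C)C)(C(C)C)C(C)C)CC#CC(=O)C=C(C)C
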